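## Retrosynthetic overview

1. The target is the (3R,4R)-3,4-cis-isoflavan-4-ol. Ring C (the pyran, the only ring that is built) is closed last by Mitsunobu etherification (O1–C2) of a ring A phenol onto a primary alcohol, followed by global desilylation.
2. That alcohol comes from reductive removal of an oxazolidinone auxiliary. The C3–C4 bond and both stereocentres are set in one intermolecular, auxiliary-controlled anti-aldol between an N-(arylacetyl)oxazolidinone (ring B) and 2,6-bis(allyloxy)-4-methoxybenzaldehyde (ring A).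
3. Ring B imide: from 4-hydroxy-2-methoxybenzaldehyde by bromination, Stille allylation and cross-metathesis (prenyl), silylation, one-carbon homologation to the arylacetic acid, and acylation of the auxiliary.
4. Ring A aldehyde: from 2,4,6-trimethoxybenzaldehyde by double ortho-demethylation and allylation. Its two ortho oxygens are equivalent, so either can become O1 and the other the 5-OH.

Assumption: compounds 1, 9 and 12 are bought; the route is designed on paper and has not been run.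

Abbreviations in names: ArA = 2,6-bis(allyloxy)-4-methoxyphenyl; ArB = 2-methoxy-5-(3-methylbut-2-en-1-yl)-4-(triisopropylsilyloxy)phenyl.

## Route

Step 1
Reactants: 1 4-hydroxy-2-methoxybenzaldehyde
Product: 2 5-bromo-4-hydroxy-2-methoxybenzaldehyde
Conditions: NBS (1.0 equiv), MeCN, 0 °C to rt
Reagents that add atoms: N-bromosuccinimide, O=C1CCC(=O)N1Br
Why: Electrophilic aromatic bromination goes to C5, which is ortho to the free OH, para to OMe and less hindered than C3.

Step 2
Reactants: 2 5-bromo-4-hydroxy-2-methoxybenzaldehyde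
Product: 3 5-allyl-4-hydroxy-2-methoxybenzaldehyde
Conditions: allylSnBu3 (1.2 equiv), Pd(PPh3)4 (5 mol%), DMF, 90 °C
Reagents that add atoms: allyltributylstannane, C=CC[Sn](CCCC)(CCCC)CCCC
Why: Stille cross-coupling on zerovalent palladium replaces the bromide regiospecifically and tolerates the free phenol and the aldehyde.

Step 3
Reactants: 3 5-allyl-4-hydroxy-2-methoxybenzaldehyde
Product: 4 4-hydroxy-2-methoxy-5-(3-methylbut-2-en-1-yl)benzaldehyde
Conditions: second-generation Grubbs catalyst (3 mol%), 2-methyl-2-butene/CH2Cl2, rt to 40 °C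
Reagents that add atoms: 2-methyl-2-butene, CC=C(C)C
Why: Olefin cross-metathesis with excess 2-methyl-2-butene turns the terminal allyl group into the prenyl group, with volatile propene as the by-product.

Step 4
Reactants: 4 4-hydroxy-2-methoxy-5-(3-methylbut-2-en-1-yl)benzaldehyde
Product: 5 2-methoxy-5-(3-methylbut-2-en-1-yl)-4-(triisopropylsilyloxy)benzaldehyde (ArB–CHO)
Conditions: TIPSCl, imidazole, DMF, rt
Reagents that add atoms: chlorotriisopropylsilane, CC(C)[Si](Cl)(C(C)C)C(C)C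
Why: Silylation of the phenol gives a robust aryl TIPS ether that is orthogonal to the allyl ethers of ring A and is removed at the end with fluoride.

Step 5
Reactants: 5 ArB–CHO
Product: 6 ArB–CH=CH–OMe (β-methoxystyrene, E/Z mixture)
Conditions: MeOCH2PPh3Cl, NaN(SiMe3)2, THF, 0 °C to rt
Reagents that add atoms: (methoxymethyl)triphenylphosphonium chloride, COC[P+](c1ccccc1)(c1ccccc1)c1ccccc1.[Cl-]
Why: Wittig olefination with the methoxymethylene ylide adds the one extra carbon as a masked aldehyde; the alkene geometry is irrelevant.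

Step 6
Reactants: 6 ArB–CH=CH–OMe
Product: 7 2-ArB-acetaldehyde
Conditions: 3 M HCl (aq), THF, rt
Reagents that add atoms: water, O
Why: Acid hydrolysis of the enol ether frees the arylacetaldehyde, while the aryl TIPS ether and the trisubstituted prenyl alkene survive dilute aqueous acid at rt.

Step 7
Reactants: 7 2-ArB-acetaldehyde
Product: 8 2-ArB-acetic acid
Conditions: NaClO2, NaH2PO4, 2-methyl-2-butene (excess), t-BuOH/H2O, 0 °C to rt
Reagents that add atoms: sodium chlorite, [Na+].[O-]Cl=O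
Why: Pinnick oxidation converts the aldehyde to the acid at pH 4, and the excess alkene scavenger traps HOCl so that the prenyl group and the electron-rich ring are not chlorinated.

Step 8
Reactants: 8 2-ArB-acetic acid; 9 (R)-4-benzyl-2-oxazolidinone
Product: 11 (R)-4-benzyl-3-(2-ArB-acetyl)oxazolidin-2-one, via mixed pivalic anhydride 10 (not isolated)
Conditions: PivCl, Et3N, THF, −20 °C; then 9, LiCl, −20 °C to rt
Reagents that add atoms: none
Why: N-acylation of the oxazolidinone through the mixed pivalic anhydride (LiCl-promoted) installs the Evans auxiliary without strong base.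

Step 9
Reactants: 12 2,4,6-trimethoxybenzaldehyde
Product: 13 2,6-dihydroxy-4-methoxybenzaldehyde
Conditions: AlCl3 (4–5 equiv), CH2Cl2, 0 °C to reflux; then 1 M HCl
Reagents that add atoms: none
Why: Chelation-directed Lewis-acid ether cleavage removes only the two methoxy groups ortho to the formyl group, because AlCl3 bound to the carbonyl oxygen activates them while the para methoxy group is not chelated.

Step 10
Reactants: 13 2,6-dihydroxy-4-methoxybenzaldehyde
Product: 14 2,6-bis(allyloxy)-4-methoxybenzaldehyde (ArA–CHO)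
Conditions: allyl bromide (3 equiv), K2CO3, DMF, 60 °C
Reagents that add atoms: allyl bromide, C=CCBr
Why: Williamson etherification of both phenols gives a symmetrical aldehyde whose allyl ethers are later removed under neutral palladium catalysis.

Step 11
Reactants: 11 (R)-4-benzyl-3-(2-ArB-acetyl)oxazolidin-2-one; 14 ArA–CHO
Product: 16 (R)-4-benzyl-3-[(2S,3R)-3-ArA-3-hydroxy-2-ArB-propanoyl]oxazolidin-2-one, via TMS ether 15 (not isolated)
Conditions: MgCl2 (0.2 equiv), Et3N, TMSCl, EtOAc, rt, 24 h; then HF·pyridine, pyridine, THF, 0 °C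
Reagents that add atoms: none
Why: In this Evans magnesium halide-catalysed anti-aldol the Mg-chelated Z-enolate of 11 adds to 14 through a boat-like transition state on the face opposite the benzyl group, which sets both stereocentres (2S,3R in the adduct, C3 and C4 of the target), while silylation of the aldolate by TMSCl makes the addition irreversible and the TMS group is then removed with buffered HF.

Step 12
Reactants: 16 (R)-4-benzyl-3-[(2S,3R)-3-ArA-3-hydroxy-2-ArB-propanoyl]oxazolidin-2-one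
Product: 17 (R)-4-benzyl-3-[(2S,3R)-3-ArA-3-(tert-butyldimethylsilyloxy)-2-ArB-propanoyl]oxazolidin-2-one
Conditions: TBSOTf, 2,6-lutidine, CH2Cl2, −78 to 0 °C
Reagents that add atoms: tert-butyldimethylsilyl trifluoromethanesulfonate, CC(C)(C)[Si](C)(C)OS(=O)(=O)C(F)(F)F
Why: Silylation of the hindered secondary alcohol under non-acidic conditions masks the ionisable, very electron-rich benzylic carbinol for the steps that follow, and the stereocentres are untouched.

Step 13
Reactants: 17 (R)-4-benzyl-3-[(2S,3R)-3-ArA-3-(tert-butyldimethylsilyloxy)-2-ArB-propanoyl]oxazolidin-2-one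
Product: 18 (2R,3R)-3-ArA-3-(tert-butyldimethylsilyloxy)-2-ArB-propan-1-ol
Conditions: LiBH4, MeOH (1 equiv), Et2O/THF, 0 °C
Reagents that add atoms: none
Why: Reductive removal of the Evans auxiliary by hydride attack on the exocyclic imide carbonyl gives the primary alcohol (the future C2) without touching either stereocentre, and the auxiliary is recovered.

Step 14
Reactants: 18 (2R,3R)-3-ArA-3-(tert-butyldimethylsilyloxy)-2-ArB-propan-1-ol
Product: 19 2-[(1R,2R)-1-(tert-butyldimethylsilyloxy)-3-hydroxy-2-ArB-propyl]-5-methoxybenzene-1,3-diol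
Conditions: Pd(PPh3)4 (5 mol%), morpholine (6 equiv), THF, rt to 40 °C
Reagents that add atoms: none
Why: Tsuji–Trost deallylation on zerovalent palladium with morpholine as allyl acceptor frees both ring A phenols under neutral conditions that leave the C-prenyl group, the silyl ethers and the benzylic centre alone.

Step 15
Reactants: 19 2-[(1R,2R)-1-(tert-butyldimethylsilyloxy)-3-hydroxy-2-ArB-propyl]-5-methoxybenzene-1,3-diol
Product: 20 (3R,4R)-4-(tert-butyldimethylsilyloxy)-7-methoxy-3-ArB-chroman-5-ol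
Conditions: PPh3, DIAD, THF (0.02 M), 0 °C to rt
Reagents that add atoms: none
Why: Intramolecular Mitsunobu etherification (6-exo attack of a phenol on the activated primary alcohol) closes ring C, and because the two phenols are equivalent and no stereocentre reacts, a single (3R,4R) chroman results.

Step 16
Reactants: 20 (3R,4R)-4-(tert-butyldimethylsilyloxy)-7-methoxy-3-ArB-chroman-5-ol
Product: 21 (3R,4R)-3-[4-hydroxy-2-methoxy-5-(3-methylbut-2-en-1-yl)phenyl]-7-methoxychromane-4,5-diol (target)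
Conditions: TBAF (3 equiv), AcOH (3 equiv), THF, 0 °C to rt
Reagents that add atoms: none
Why: Fluoride-mediated desilylation removes the aryl TIPS and the secondary TBS ether in one operation, and the acetic acid buffer keeps the acid- and base-sensitive benzylic alcohol and phenols intact.

## Compound list

1 | 4-hydroxy-2-methoxybenzaldehyde | COc1cc(O)ccc1C=O | starting material
2 | 5-bromo-4-hydroxy-2-methoxybenzaldehyde | COc1cc(O)c(Br)cc1C=O | intermediate
3 | 5-allyl-4-hydroxy-2-methoxybenzaldehyde | COc1cc(O)c(CC=C)cc1C=O | intermediate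
4 | 4-hydroxy-2-methoxy-5-(3-methylbut-2-en-1-yl)benzaldehyde | COc1cc(O)c(CC=C(C)C)cc1C=O | intermediate
5 | 2-methoxy-5-(3-methylbut-2-en-1-yl)-4-(triisopropylsilyloxy)benzaldehyde | COc1cc(O[Si](C(C)C)(C(C)C)C(C)C)c(CC=C(C)C)cc1C=O | intermediate
6 | ArB–CH=CH–OMe, E/Z mixture | COC=Cc1cc(CC=C(C)C)c(O[Si](C(C)C)(C(C)C)C(C)C)cc1OC | intermediate
7 | 2-ArB-acetaldehyde | O=CCc1cc(CC=C(C)C)c(O[Si](C(C)C)(C(C)C)C(C)C)cc1OC | intermediate
8 | 2-ArB-acetic acid | OC(=O)Cc1cc(CC=C(C)C)c(O[Si](C(C)C)(C(C)C)C(C)C)cc1OC | intermediate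
9 | (R)-4-benzyl-2-oxazolidinone | O=C1N[C@H](Cc2ccccc2)CO1 | starting material
10 | mixed anhydride of 8 with pivalic acid | CC(C)(C)C(=O)OC(=O)Cc1cc(CC=C(C)C)c(O[Si](C(C)C)(C(C)C)C(C)C)cc1OC | intermediate
11 | (R)-4-benzyl-3-(2-ArB-acetyl)oxazolidin-2-one | O=C1OC[C@@H](Cc2ccccc2)N1C(=O)Cc1cc(CC=C(C)C)c(O[Si](C(C)C)(C(C)C)C(C)C)cc1OC | intermediate
12 | 2,4,6-trimethoxybenzaldehyde | COc1cc(OC)c(C=O)c(OC)c1 | starting material
13 | 2,6-dihydroxy-4-methoxybenzaldehyde | COc1cc(O)c(C=O)c(O)c1 | intermediate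
14 | 2,6-bis(allyloxy)-4-methoxybenzaldehyde | COc1cc(OCC=C)c(C=O)c(OCC=C)c1 | intermediate
15 | (R)-4-benzyl-3-[(2S,3R)-3-ArA-2-ArB-3-(trimethylsilyloxy)propanoyl]oxazolidin-2-one | O=C1OC[C@@H](Cc2ccccc2)N1C(=O)[C@@H](c1cc(CC=C(C)C)c(O[Si](C(C)C)(C(C)C)C(C)C)cc1OC)[C@@H](O[Si](C)(C)C)c1c(OCC=C)cc(OC)cc1OCC=C | intermediate
16 | (R)-4-benzyl-3-[(2S,3R)-3-ArA-3-hydroxy-2-ArB-propanoyl]oxazolidin-2-one | O=C1OC[C@@H](Cc2ccccc2)N1C(=O)[C@@H](c1cc(CC=C(C)C)c(O[Si](C(C)C)(C(C)C)C(C)C)cc1OC)[C@@H](O)c1c(OCC=C)cc(OC)cc1OCC=C | intermediate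
17 | (R)-4-benzyl-3-[(2S,3R)-3-ArA-3-(tert-butyldimethylsilyloxy)-2-ArB-propanoyl]oxazolidin-2-one | O=C1OC[C@@H](Cc2ccccc2)N1C(=O)[C@@H](c1cc(CC=C(C)C)c(O[Si](C(C)C)(C(C)C)C(C)C)cc1OC)[C@@H](O[Si](C)(C)C(C)(C)C)c1c(OCC=C)cc(OC)cc1OCC=C | intermediate
18 | (2R,3R)-3-ArA-3-(tert-butyldimethylsilyloxy)-2-ArB-propan-1-ol | OC[C@@H](c1cc(CC=C(C)C)c(O[Si](C(C)C)(C(C)C)C(C)C)cc1OC)[C@@H](O[Si](C)(C)C(C)(C)C)c1c(OCC=C)cc(OC)cc1OCC=C | intermediate
19 | 2-[(1R,2R)-1-(tert-butyldimethylsilyloxy)-3-hydroxy-2-ArB-propyl]-5-methoxybenzene-1,3-diol | OC[C@@H](c1cc(CC=C(C)C)c(O[Si](C(C)C)(C(C)C)C(C)C)cc1OC)[C@@H](O[Si](C)(C)C(C)(C)C)c1c(O)cc(OC)cc1O | intermediate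
20 | (3R,4R)-4-(tert-butyldimethylsilyloxy)-7-methoxy-3-ArB-chroman-5-ol | COc1cc(O)c2c(c1)OC[C@@H](c1cc(CC=C(C)C)c(O[Si](C(C)C)(C(C)C)C(C)C)cc1OC)[C@H]2O[Si](C)(C)C(C)(C)C | intermediate
21 | (3R,4R)-3-[4-hydroxy-2-methoxy-5-(3-methylbut-2-en-1-yl)phenyl]-7-methoxychromane-4,5-diol | COc1cc(O)c2c(c1)OC[C@@H](c1cc(CC=C(C)C)c(O)cc1OC)[C@H]2O | target

## Step count and risks

Total steps: 16. Longest linear sequence: 14 steps (steps 1–8, then 11–16); steps 9–10 are the convergent branch.

**Step 11 (anti-aldol).** This is the most exposed step. Aldehyde 14 is di-ortho-substituted and very electron-rich, so conversion may be low, and the anti/syn ratio for an α-aryl imide is not assured. The fallback sets out from acid 8 (with aldehyde 14) and comes back to the route at 21.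
- Acid 8 is coupled with (S)-4-benzyl-2-oxazolidinone, as in step 8, to give the (S)-configured imide F1.
- The stoichiometric boron aldol (Bu2BOTf, i-Pr2NEt, CH2Cl2, −78 to 0 °C, buffered H2O2 work-up) with 14 gives the Evans syn adduct F2. This has the correct C3 configuration but is epimeric at the future C4.
- LiBH4 gives the syn diol F3, Pd(PPh3)4/morpholine gives the bis-phenol F4, and Mitsunobu closure gives the trans-isoflavan-4-ol F5.
- TBSCl/imidazole silylates the 5-OH selectively to the 5-O-TBS ether F6, and Dess–Martin periodinane (NaHCO3-buffered) gives the (3R)-isoflavanone F7.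
- LiBH(s-Bu)3 in THF at −78 °C delivers hydride equatorially and gives the cis alcohol F8. This step must be kept cold and quenched cold so that C3 does not epimerise.
- TBAF/AcOH then gives 21.

**Step 13 (reductive removal of the auxiliary).** The acyl group of 17 is flanked by an α-aryl group and a β-silyloxy, di-ortho-substituted aryl carbinol, so hydride may open the oxazolidinone ring instead. The fallback sets out from 16 and comes back at 18.
- The free β-hydroxy imide 16 is reduced first (LiBH4, MeOH, THF, 0 °C), where the neighbouring alkoxide helps exocyclic attack, to give the anti diol F9.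
- Both hydroxyls are silylated (TBSOTf, 2,6-lutidine) to the bis-TBS ether F10.
- The primary silyl ether alone is cleaved (HF·pyridine, pyridine, THF, 0 °C) to give 18.

**Step 6 (enol ether hydrolysis).** A conjugated β-methoxystyrene may need acid strong enough to hydrate the prenyl group, and the arylacetaldehyde 7 is fragile. The fallback sets out from aldehyde 5 and comes back at acid 8.
- Methylenation (Ph3PCH3Br, NaN(SiMe3)2, THF) gives the styrene F11.
- Hydroboration with 9-BBN, which selects the terminal vinyl group over the trisubstituted prenyl alkene, followed by NaBO3 oxidation gives the 2-arylethanol F12.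
- Oxidation with TEMPO (cat.)/PhI(OAc)2 in MeCN/H2O gives acid 8 with no acidic step.

Further compounds

F1 | step 11 | (S)-4-benzyl-3-(2-ArB-acetyl)oxazolidin-2-one | O=C1OC[C@H](Cc2ccccc2)N1C(=O)Cc1cc(CC=C(C)C)c(O[Si](C(C)C)(C(C)C)C(C)C)cc1OC
F2 | step 11 | (S)-4-benzyl-3-[(2S,3S)-3-ArA-3-hydroxy-2-ArB-propanoyl]oxazolidin-2-one | O=C1OC[C@H](Cc2ccccc2)N1C(=O)[C@@H](c1cc(CC=C(C)C)c(O[Si](C(C)C)(C(C)C)C(C)C)cc1OC)[C@H](O)c1c(OCC=C)cc(OC)cc1OCC=C
F3 | step 11 | (1S,2R)-1-ArA-2-ArB-propane-1,3-diol | OC[C@@H](c1cc(CC=C(C)C)c(O[Si](C(C)C)(C(C)C)C(C)C)cc1OC)[C@H](O)c1c(OCC=C)cc(OC)cc1OCC=C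
F4 | step 11 | 2-[(1S,2R)-1,3-dihydroxy-2-ArB-propyl]-5-methoxybenzene-1,3-diol | OC[C@@H](c1cc(CC=C(C)C)c(O[Si](C(C)C)(C(C)C)C(C)C)cc1OC)[C@H](O)c1c(O)cc(OC)cc1O
F5 | step 11 | (3R,4S)-7-methoxy-3-ArB-chromane-4,5-diol (trans) | COc1cc(O)c2c(c1)OC[C@@H](c1cc(CC=C(C)C)c(O[Si](C(C)C)(C(C)C)C(C)C)cc1OC)[C@@H]2O
F6 | step 11 | (3R,4S)-5-(tert-butyldimethylsilyloxy)-7-methoxy-3-ArB-chroman-4-ol | COc1cc(O[Si](C)(C)C(C)(C)C)c2c(c1)OC[C@@H](c1cc(CC=C(C)C)c(O[Si](C(C)C)(C(C)C)C(C)C)cc1OC)[C@@H]2O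
F7 | step 11 | (3R)-5-(tert-butyldimethylsilyloxy)-7-methoxy-3-ArB-chroman-4-one | COc1cc(O[Si](C)(C)C(C)(C)C)c2c(c1)OC[C@@H](c1cc(CC=C(C)C)c(O[Si](C(C)C)(C(C)C)C(C)C)cc1OC)C2=O
F8 | step 11 | (3R,4R)-5-(tert-butyldimethylsilyloxy)-7-methoxy-3-ArB-chroman-4-ol (cis) | COc1cc(O[Si](C)(C)C(C)(C)C)c2c(c1)OC[C@@H](c1cc(CC=C(C)C)c(O[Si](C(C)C)(C(C)C)C(C)C)cc1OC)[C@H]2O
F9 | step 13 | (1R,2R)-1-ArA-2-ArB-propane-1,3-diol | OC[C@@H](c1cc(CC=C(C)C)c(O[Si](C(C)C)(C(C)C)C(C)C)cc1OC)[C@@H](O)c1c(OCC=C)cc(OC)cc1OCC=C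
F10 | step 13 | (1R,2R)-1-ArA-2-ArB-1,3-bis(tert-butyldimethylsilyloxy)propane | CC(C)(C)[Si](C)(C)OC[C@@H](c1cc(CC=C(C)C)c(O[Si](C(C)C)(C(C)C)C(C)C)cc1OC)[C@@H](O[Si](C)(C)C(C)(C)C)c1c(OCC=C)cc(OC)cc1OCC=C
F11 | step 6 | ArB–CH=CH2 (2-methoxy-5-prenyl-4-(triisopropylsilyloxy)styrene) | C=Cc1cc(CC=C(C)C)c(O[Si](C(C)C)(C(C)C)C(C)C)cc1OC
F12 | step 6 | 2-ArB-ethanol | OCCc1cc(CC=C(C)C)c(O[Si](C(C)C)(C(C)C)C(C)C)cc1OC
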